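All runs were generated by integration for an exercise, and the scatter is random.

We must decide whether this flask is worth running to 30 h for chains of 60 units.

| setting | summer | flask |
|---|---|---|
| L | 3 M | 3.0 M |
| D | 30 mM | 30 mM |
| remark | the very flask that is asked about, followed so far |  |
| time |  | 30 h |

summer run (percent of the L charged)

| time / h | G / % | L / % |
|---|---|---|
| 1.33 | 3.2 | 89.8 |
| 2.00 | 4.0 | 87.5 |
| 3.00 | 6.8 | 77.9 |
| 4.00 | 9.6 | 71.2 |
| 6.00 | 11.6 | 60.0 |
| 10.0 | 20.6 | 45.6 |
| 15.0 | 23.0 | 28.5 |

(each reading ± 1 percentage point)

- the average divides the monomer in chains by the number of chains begun, living and dead together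
- the earlier runs do not show the number of chains; that part of a forecast is a guess

- whether the average number of monomer units in a chain (chains begun, living or dead) reaches 60 by 30 h (yes / no)
- average number of monomer units in a chain (chains begun, living or dead) at 30 h

The bench rule is our zero of the scale: if every D begins one chain and every L charged enters a chain, the length is L charged over D charged, 100, which is more than the 60 wanted. Its border is a ratio: 0.600 of the L charged has to stand as G. At 15.0 h the summer run reads 23.0 % as G with 28.5 % of L left, so 0.322 of the L consumed is in chains. We carry this chain share, G gained per L consumed, which is the selectivity towards chains.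

The share is less than the border, so the rule stops working here. With one chain per D and this share, we reckon a length of 32.2 for this flask emptied of L, and 60 would take fewer than 0.537 chains per D, a count the readings do not show. The summer readings of L fall like a first-order lag, so we reckon that a second 15.0 h multiplies L by the same factor and leaves 8.12 %. Our length at 30 h, with one chain per D, is therefore 29.6.

The forecast says no and 33, more than our figure, and of the chain count it says: “Incomplete initiation would raise it, and transfer would lower it.”

    L + D → Z + G (k = 0.00970 L mol⁻¹ min⁻¹)
    L + Z → G + Z, rate k2*[Z]*[L] (k = 0.0160 L mol⁻¹ min⁻¹)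
    L → Q (k = 9.00 × 10⁻⁴ min⁻¹)
    2 D → X (k = 0.0460 L mol⁻¹ min⁻¹)

The answer for the flask is no, with a length of 31.9. At 30.0 h the flask holds 30.4 % as G, 60.9 % as Q and 8.73 % as L, a chain share of 0.333. Left to 300 h, its length is 34.9, still less than 60. The neighbour flask with D at 0.012 M has a charge ratio of 250 and a chain share of 0.171, about half of the flask's. From its 14.7 % as G, one chain per D reckons 36.6, and that neighbour flask gives 37.3.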